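## Retrosynthetic overview

1. Target ⇐ C2 acetylation, C6 veratroylation and C6-hydroxyl-directed epoxidation of the 2-silyloxy-dauc-8-ene-4,6-diol 13.
2. Seven-membered ring of 13 ⇐ ring-closing metathesis (C8=C9) of cyclopentane 12; C6 ⇐ chelation-controlled methallylation of aldehyde 11.
3. C4 ⇐ isopropyl addition to cyclopentanone 9; C1 and C5 ⇐ conjugate methylation and hydroxymethylation of enone 7, both steered by the C2 silyloxy group.
4. Enone 7 ⇐ Stork–Danheiser transposition of 5; the C2 stereocenter of 5 ⇐ a proposed enantioselective Rubottom oxidation of the silyl dienol ether of 3-ethoxycyclopent-2-en-1-one (1).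
5. Ring order: five-membered ring (from 1) first, seven-membered ring by metathesis second, oxirane last.

Assumption: the SMILES is read as the absolute configuration (1R,2S,4R,5S,6S,8R,9S) in daucane numbering (C1 quaternary ring-fusion carbon with CH3; C2, C3, C4 in the five-membered ring; C5 ring-fusion CH; C6 to C10 in the seven-membered ring), and this numbering is used for ring carbons throughout.

## Route

Step 1
Reactants: 1 3-ethoxycyclopent-2-en-1-one
Product: 3 tert-butyl[(4-ethoxycyclopenta-1,4-dien-1-yl)oxy]dimethylsilane, via lithium dienolate 2 (not isolated)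
Conditions: LiN(iPr)2, THF, −78 °C; TBSOTf, −78 → 0 °C; cold pentane/aq. NaHCO3 work-up, used at once
Reagents that add atoms: tert-butyldimethylsilyl trifluoromethanesulfonate (TBSOTf), CC(C)(C)[Si](C)(C)OS(=O)(=O)C(F)(F)F
Why: Kinetic deprotonation of the vinylogous ester at the CH2 next to the carbonyl and O-silylation of the cross-conjugated enolate (silyl enol ether formation) give the 2-silyloxy diene; no stereocenter is formed.

Step 2
Reactants: 3 tert-butyl[(4-ethoxycyclopenta-1,4-dien-1-yl)oxy]dimethylsilane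
Product: 5 (5S)-5-[(tert-butyldimethylsilyl)oxy]-3-ethoxycyclopent-2-en-1-one, via silyloxy epoxide 4 (not isolated)
Conditions: 1,2:4,5-di-O-isopropylidene-β-L-erythro-2,3-hexodiulo-2,6-pyranose (enantiomer of the Shi ketone, 30 mol%), KHSO5 (Oxone, 2KHSO5·KHSO4·K2SO4), K2CO3, Bu4NHSO4, aq. Na2B4O7 buffer pH 10.5, MeCN/CH2(OMe)2/H2O, −10 °C; SiO2 filtration
Reagents that add atoms: potassium peroxymonosulfate KHSO5, [K+].[O-]S(=O)(=O)OO
Why: Proposed new method: an enantioselective Rubottom oxidation with silyl transfer on a cross-conjugated cyclic silyl dienol ether, in which the chiral dioxirane formed from the ketone and KHSO5 epoxidises only the enol-ether bond whose CH terminus is activated by both oxygen donors, through the usual spiro transition state (the L-fructose-derived catalyst is predicted to give 5S because the D-series gives the R,R sense with 1-arylcycloalkenes and the silyloxy group takes the place of the aryl group), after which oxirane 4 opens to the vinylogous oxocarbenium ion and a 1,4 oxygen-to-oxygen silyl shift gives the silyloxy enone without touching the new C–O bond; the closest known reaction types are the Shi asymmetric epoxidation of simple silyl enol ethers and enol esters and the racemic Rubottom oxidation.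

Step 3
Reactants: 5 (5S)-5-[(tert-butyldimethylsilyl)oxy]-3-ethoxycyclopent-2-en-1-one
Product: 7 (4S)-4-[(tert-butyldimethylsilyl)oxy]-3-(prop-2-en-1-yl)cyclopent-2-en-1-one, via chloromagnesium alkoxide 6 (not isolated)
Conditions: CH2=CHCH2MgCl, THF, −78 → 0 °C; then 1 M aq. HCl, 0 °C → rt, 30 min
Reagents that add atoms: allylmagnesium chloride, C=CC[Mg]Cl; water, O
Why: Stork–Danheiser transposition, in which 1,2-addition of the allyl Grignard reagent to the vinylogous-ester carbonyl and acid hydrolysis/dehydration of alkoxide 6 move the carbonyl and give the β-allyl enone; the silyloxy stereocenter is untouched and the carbinol center of 6 is destroyed.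

Step 4
Reactants: 7 (4S)-4-[(tert-butyldimethylsilyl)oxy]-3-(prop-2-en-1-yl)cyclopent-2-en-1-one
Product: 8 tert-butyl({(1S,2R)-2-methyl-2-(prop-2-en-1-yl)-4-[(trimethylsilyl)oxy]cyclopent-3-en-1-yl}oxy)dimethylsilane
Conditions: MeMgCl, CuBr·SMe2 (10 mol%), TMSCl, HMPA, THF, −78 °C; Et3N/pentane work-up
Reagents that add atoms: methylmagnesium chloride, C[Mg]Cl; chlorotrimethylsilane, C[Si](C)(C)Cl
Why: Copper-catalysed, TMSCl-accelerated conjugate addition of the methyl Grignard reagent (Kuwajima-type conditions) to the β,β-disubstituted enone places CH3 anti to the neighbouring silyloxy group, as in prostaglandin-type 4-silyloxycyclopentenone additions, which sets quaternary C1, and the enolate is trapped regiospecifically as the TMS enol ether.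

Step 5
Reactants: 8 tert-butyl({(1S,2R)-2-methyl-2-(prop-2-en-1-yl)-4-[(trimethylsilyl)oxy]cyclopent-3-en-1-yl}oxy)dimethylsilane
Product: 9 (2S,3R,4S)-4-[(tert-butyldimethylsilyl)oxy]-2-(hydroxymethyl)-3-methyl-3-(prop-2-en-1-yl)cyclopentan-1-one
Conditions: 37% aq. HCHO, Yb(OTf)3 (10 mol%), THF, rt
Reagents that add atoms: formaldehyde, C=O
Why: Lanthanide-triflate-catalysed aqueous Mukaiyama aldol (hydroxymethylation) in which formaldehyde approaches C5 on the face of the C1 methyl group, away from the C1 allyl group and the cis C2 silyloxy group, so that CH2OH ends trans to allyl (moderate to good dr expected, minor epimer removed by chromatography).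

Step 6
Reactants: 9 (2S,3R,4S)-4-[(tert-butyldimethylsilyl)oxy]-2-(hydroxymethyl)-3-methyl-3-(prop-2-en-1-yl)cyclopentan-1-one
Product: 10 (1R,2S,3R,4S)-4-[(tert-butyldimethylsilyl)oxy]-2-(hydroxymethyl)-3-methyl-1-(propan-2-yl)-3-(prop-2-en-1-yl)cyclopentan-1-ol
Conditions: iPrMgCl/CeCl3 (4 equiv each, premixed in THF), −78 → −30 °C; aq. NH4Cl
Reagents that add atoms: isopropylmagnesium chloride, CC(C)[Mg]Cl
Why: Organocerium (Imamoto) addition suppresses enolisation, loss of the β-silyloxy group and hydride reduction; after the first equivalent forms the primary alkoxide, isopropyl attacks the ketone anti to the adjacent C5 substituent, so the new C4 hydroxyl is cis to the C5 side chain (4R in daucane numbering).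

Step 7
Reactants: 10 (1R,2S,3R,4S)-4-[(tert-butyldimethylsilyl)oxy]-2-(hydroxymethyl)-3-methyl-1-(propan-2-yl)-3-(prop-2-en-1-yl)cyclopentan-1-ol
Product: 11 (1R,2R,4S,5R)-4-[(tert-butyldimethylsilyl)oxy]-2-hydroxy-5-methyl-2-(propan-2-yl)-5-(prop-2-en-1-yl)cyclopentane-1-carbaldehyde
Conditions: Dess–Martin periodinane, CH2Cl2, 0 °C → rt; used at once
Reagents that add atoms: none
Why: Dess–Martin oxidation converts the primary alcohol into the aldehyde under neutral, non-epimerising conditions, while the tertiary alcohol cannot be oxidised.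

Step 8
Reactants: 11 (1R,2R,4S,5R)-4-[(tert-butyldimethylsilyl)oxy]-2-hydroxy-5-methyl-2-(propan-2-yl)-5-(prop-2-en-1-yl)cyclopentane-1-carbaldehyde
Product: 12 (1R,2S,3R,4S)-4-[(tert-butyldimethylsilyl)oxy]-2-[(1S)-1-hydroxy-3-methylbut-3-en-1-yl]-3-methyl-1-(propan-2-yl)-3-(prop-2-en-1-yl)cyclopentan-1-ol
Conditions: CH2=C(CH3)CH2MgCl (2.5 equiv), THF, −78 °C; aq. NH4Cl
Reagents that add atoms: 2-methylallylmagnesium chloride, CC(=C)C[Mg]Cl
Why: Chelation-controlled (Cram-chelate) Grignard allylation in which the magnesium alkoxide of the C4 hydroxyl, cis to the formyl group, holds the aldehyde in a six-membered chelate and the methallyl group adds to the exposed face on the side of H5, away from quaternary C1, giving the 6S alcohol.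

Step 9
Reactants: 12 (1R,2S,3R,4S)-4-[(tert-butyldimethylsilyl)oxy]-2-[(1S)-1-hydroxy-3-methylbut-3-en-1-yl]-3-methyl-1-(propan-2-yl)-3-(prop-2-en-1-yl)cyclopentan-1-ol
Product: 13 (1R,2S,4R,5S,6S)-2-[(tert-butyldimethylsilyl)oxy]dauc-8-ene-4,6-diol
Conditions: second-generation Grubbs catalyst RuCl2(=CHPh)(PCy3)(H2IMes) (5 mol%), CH2Cl2 (0.005 M), 40 °C
Reagents that add atoms: none
Why: Ring-closing metathesis of the allyl and methallyl olefins forms the trisubstituted C8=C9 bond and the seven-membered ring with loss of ethene; the trans ring fusion is already fixed at C1 and C5, and free hydroxyls are tolerated.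

Step 10
Reactants: 13 (1R,2S,4R,5S,6S)-2-[(tert-butyldimethylsilyl)oxy]dauc-8-ene-4,6-diol
Product: 14 (1R,2S,4R,5S,6S,8R,9S)-2-[(tert-butyldimethylsilyl)oxy]-8,9-epoxydaucane-4,6-diol
Conditions: VO(acac)2 (5 mol%), tBuOOH (decane solution), CH2Cl2, 0 °C → rt
Reagents that add atoms: tert-butyl hydroperoxide, CC(C)(C)OO
Why: Hydroxyl-directed vanadium-catalysed epoxidation of a cyclic homoallylic alcohol, in which the vanadate ester of the C6 hydroxyl delivers oxygen to the same face of C8=C9 and so sets C8 and C9 with the oxirane cis to the C6 oxygen.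

Step 11
Reactants: 14 (1R,2S,4R,5S,6S,8R,9S)-2-[(tert-butyldimethylsilyl)oxy]-8,9-epoxydaucane-4,6-diol
Product: 15 (1R,2S,4R,5S,6S,8R,9S)-2-[(tert-butyldimethylsilyl)oxy]-8,9-epoxy-4-hydroxydaucan-6-yl 3,4-dimethoxybenzoate
Conditions: 3,4-dimethoxybenzoyl chloride, Et3N, 4-(dimethylamino)pyridine (cat.), CH2Cl2, 0 °C → rt
Reagents that add atoms: 3,4-dimethoxybenzoyl chloride, COc1ccc(C(Cl)=O)cc1OC
Why: Nucleophile-catalysed acylation of the only secondary hydroxyl; the tertiary C4 hydroxyl is too hindered to react and the basic medium leaves the oxirane intact.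

Step 12
Reactants: 15 (1R,2S,4R,5S,6S,8R,9S)-2-[(tert-butyldimethylsilyl)oxy]-8,9-epoxy-4-hydroxydaucan-6-yl 3,4-dimethoxybenzoate
Product: 16 (1R,2S,4R,5S,6S,8R,9S)-8,9-epoxy-2,4-dihydroxydaucan-6-yl 3,4-dimethoxybenzoate
Conditions: Bu4NF, AcOH (1:1), THF, rt → 40 °C
Reagents that add atoms: none
Why: Acetic-acid-buffered fluoride desilylation removes the silyl ether without opening the oxirane or cleaving the aryl ester, and acyl migration is not possible because the C2 and C6 oxygens are remote.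

Step 13
Reactants: 16 (1R,2S,4R,5S,6S,8R,9S)-8,9-epoxy-2,4-dihydroxydaucan-6-yl 3,4-dimethoxybenzoate
Product: 17 (1R,2S,4R,5S,6S,8R,9S)-2-acetoxy-8,9-epoxy-4-hydroxydaucan-6-yl 3,4-dimethoxybenzoate (CNP0330776.2)
Conditions: Ac2O, pyridine, 4-(dimethylamino)pyridine (cat.), CH2Cl2, rt
Reagents that add atoms: acetic anhydride, CC(=O)OC(C)=O
Why: Nucleophile-catalysed acetylation of the secondary C2 hydroxyl; the tertiary C4 hydroxyl next to isopropyl is not acetylated at room temperature, so the target results.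

## Compound list

1 | 3-ethoxycyclopent-2-en-1-one | CCOC1=CC(=O)CC1 | starting material
2 | lithium 4-ethoxycyclopenta-1,4-dien-1-olate | [Li+].[O-]C1=CCC(OCC)=C1 | intermediate
3 | tert-butyl[(4-ethoxycyclopenta-1,4-dien-1-yl)oxy]dimethylsilane | CCOC1=CC(O[Si](C)(C)C(C)(C)C)=CC1 | intermediate
4 | tert-butyl{[(1S,5S)-3-ethoxy-6-oxabicyclo[3.1.0]hex-2-en-1-yl]oxy}dimethylsilane | CCOC1=C[C@@]2(O[Si](C)(C)C(C)(C)C)O[C@H]2C1 | intermediate
5 | (5S)-5-[(tert-butyldimethylsilyl)oxy]-3-ethoxycyclopent-2-en-1-one | CCOC1=CC(=O)[C@@H](O[Si](C)(C)C(C)(C)C)C1 | intermediate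
6 | chloromagnesium (5S)-5-[(tert-butyldimethylsilyl)oxy]-3-ethoxy-1-(prop-2-en-1-yl)cyclopent-2-en-1-olate (both C1 epimers) | CCOC1=CC(CC=C)(O[Mg]Cl)[C@@H](O[Si](C)(C)C(C)(C)C)C1 | intermediate
7 | (4S)-4-[(tert-butyldimethylsilyl)oxy]-3-(prop-2-en-1-yl)cyclopent-2-en-1-one | C=CCC1=CC(=O)C[C@@H]1O[Si](C)(C)C(C)(C)C | intermediate
8 | tert-butyl({(1S,2R)-2-methyl-2-(prop-2-en-1-yl)-4-[(trimethylsilyl)oxy]cyclopent-3-en-1-yl}oxy)dimethylsilane (CH3 trans to OTBS) | C[Si](C)(C)OC1=C[C@@](C)(CC=C)[C@@H](O[Si](C)(C)C(C)(C)C)C1 | intermediate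
9 | (2S,3R,4S)-4-[(tert-butyldimethylsilyl)oxy]-2-(hydroxymethyl)-3-methyl-3-(prop-2-en-1-yl)cyclopentan-1-one (CH2OH cis to CH3, trans to allyl) | OC[C@H]1C(=O)C[C@H](O[Si](C)(C)C(C)(C)C)[C@]1(C)CC=C | intermediate
10 | (1R,2S,3R,4S)-4-[(tert-butyldimethylsilyl)oxy]-2-(hydroxymethyl)-3-methyl-1-(propan-2-yl)-3-(prop-2-en-1-yl)cyclopentan-1-ol (tertiary OH cis to CH2OH) | OC[C@H]1[C@](O)(C(C)C)C[C@H](O[Si](C)(C)C(C)(C)C)[C@]1(C)CC=C | intermediate
11 | (1R,2R,4S,5R)-4-[(tert-butyldimethylsilyl)oxy]-2-hydroxy-5-methyl-2-(propan-2-yl)-5-(prop-2-en-1-yl)cyclopentane-1-carbaldehyde | O=C[C@H]1[C@](O)(C(C)C)C[C@H](O[Si](C)(C)C(C)(C)C)[C@]1(C)CC=C | intermediate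
12 | (1R,2S,3R,4S)-4-[(tert-butyldimethylsilyl)oxy]-2-[(1S)-1-hydroxy-3-methylbut-3-en-1-yl]-3-methyl-1-(propan-2-yl)-3-(prop-2-en-1-yl)cyclopentan-1-ol | C=C(C)C[C@H](O)[C@H]1[C@](O)(C(C)C)C[C@H](O[Si](C)(C)C(C)(C)C)[C@]1(C)CC=C | intermediate
13 | (1R,2S,4R,5S,6S)-2-[(tert-butyldimethylsilyl)oxy]dauc-8-ene-4,6-diol (trans-fused) | O[C@H]1CC(C)=CC[C@@]2(C)[C@@H](O[Si](C)(C)C(C)(C)C)C[C@@](O)(C(C)C)[C@H]12 | intermediate
14 | (1R,2S,4R,5S,6S,8R,9S)-2-[(tert-butyldimethylsilyl)oxy]-8,9-epoxydaucane-4,6-diol (oxirane cis to 6-OH) | O[C@H]1C[C@@]2(C)O[C@H]2C[C@@]2(C)[C@@H](O[Si](C)(C)C(C)(C)C)C[C@@](O)(C(C)C)[C@H]12 | intermediate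
15 | (1R,2S,4R,5S,6S,8R,9S)-2-[(tert-butyldimethylsilyl)oxy]-8,9-epoxy-4-hydroxydaucan-6-yl 3,4-dimethoxybenzoate | COc1ccc(C(=O)O[C@H]2C[C@@]3(C)O[C@H]3C[C@@]3(C)[C@@H](O[Si](C)(C)C(C)(C)C)C[C@@](O)(C(C)C)[C@H]23)cc1OC | intermediate
16 | (1R,2S,4R,5S,6S,8R,9S)-8,9-epoxy-2,4-dihydroxydaucan-6-yl 3,4-dimethoxybenzoate | COc1ccc(C(=O)O[C@H]2C[C@@]3(C)O[C@H]3C[C@@]3(C)[C@@H](O)C[C@@](O)(C(C)C)[C@H]23)cc1OC | intermediate
17 | (1R,2S,4R,5S,6S,8R,9S)-2-acetoxy-8,9-epoxy-4-hydroxydaucan-6-yl 3,4-dimethoxybenzoate (CNP0330776.2) | COc1ccc(C(=O)O[C@H]2C[C@@]3(C)O[C@H]3C[C@@]3(C)[C@@H](OC(C)=O)C[C@@](O)(C(C)C)[C@H]23)cc1OC | target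

## Step count and risks

Total step count: 13. Longest linear sequence: 13 steps (from 1).

The three steps most likely to fail:

1. Step 2 (the proposed new step). Diene 3 can undergo 1,5-hydrogen shift before oxidation, and both the level and the sense of asymmetric induction are untested on this diene class. The fallback uses known chemistry, replacing asymmetric oxidation by acetoxylation and enzymatic resolution; it sets out from 1 and comes back at 5. Heating 1 with Mn(OAc)3·2H2O in benzene gives racemic 4-ethoxy-2-oxocyclopent-3-en-1-yl acetate F1. Lipase-mediated hydrolysis (Amano lipase PS, pH 7 phosphate buffer, stopped near 50% conversion) is taken to leave (1S)-4-ethoxy-2-oxocyclopent-3-en-1-yl acetate F2 beside (5R)-3-ethoxy-5-hydroxycyclopent-2-en-1-one F3, which is removed by chromatography. K2CO3 in MeOH at 0 °C converts F2 into (5S)-3-ethoxy-5-hydroxycyclopent-2-en-1-one F4, and TBSCl/imidazole in DMF silylates F4 to 5.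

2. Step 6. The free β-alkoxide can undergo retro-aldol loss of formaldehyde, and the facial preference is a balance between the C5 side chain on one face and the C2 silyloxy and C1 allyl groups on the other. The fallback replaces the hydroxymethyl group by a bulky masked formyl group that carries no free alkoxide; it sets out from 8 and comes back at 11. Enol ether 8 reacts with 1,3-dithian-2-ylium tetrafluoroborate (CH2Cl2, −78 °C) on the methyl face to give (2R,3R,4S)-4-[(tert-butyldimethylsilyl)oxy]-2-(1,3-dithian-2-yl)-3-methyl-3-(prop-2-en-1-yl)cyclopentan-1-one F5. iPrMgCl/CeCl3 then adds anti to the large dithianyl group to give (1R,2R,3R,4S)-4-[(tert-butyldimethylsilyl)oxy]-2-(1,3-dithian-2-yl)-3-methyl-1-(propan-2-yl)-3-(prop-2-en-1-yl)cyclopentan-1-ol F6. MeI/CaCO3 in aqueous MeCN at 40 °C unmasks the aldehyde 11.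

3. Step 8. Allylic Grignard reagents are only weakly chelation-controlled, so the C6 ratio may be poor. The fallback sets C6 on the ring by intramolecular hydride delivery; it sets out from 11 and comes back at 13. The same addition is run without regard to selectivity, and 12 is carried forward together with its epimer (1R,2S,3R,4S)-4-[(tert-butyldimethylsilyl)oxy]-2-[(1R)-1-hydroxy-3-methylbut-3-en-1-yl]-3-methyl-1-(propan-2-yl)-3-(prop-2-en-1-yl)cyclopentan-1-ol F7. Ring-closing metathesis under the conditions of step 9 gives 13 mixed with (1R,2S,4R,5S,6R)-2-[(tert-butyldimethylsilyl)oxy]dauc-8-ene-4,6-diol F8. Dess–Martin oxidation of the mixture converges on (1R,2S,4R,5R)-2-[(tert-butyldimethylsilyl)oxy]-4-hydroxydauc-8-en-6-one F9. Evans–Saksena reduction (Me4NBH(OAc)3, MeCN/AcOH, −20 °C) delivers hydride from the face of the C4 hydroxyl and gives the anti-1,3-diol 13.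

Further compounds

F1 | step 2 | racemic 4-ethoxy-2-oxocyclopent-3-en-1-yl acetate | CCOC1=CC(=O)C(OC(C)=O)C1
F2 | step 2 | (1S)-4-ethoxy-2-oxocyclopent-3-en-1-yl acetate | CCOC1=CC(=O)[C@@H](OC(C)=O)C1
F3 | step 2 | (5R)-3-ethoxy-5-hydroxycyclopent-2-en-1-one | CCOC1=CC(=O)[C@H](O)C1
F4 | step 2 | (5S)-3-ethoxy-5-hydroxycyclopent-2-en-1-one | CCOC1=CC(=O)[C@@H](O)C1
F5 | step 6 | (2R,3R,4S)-4-[(tert-butyldimethylsilyl)oxy]-2-(1,3-dithian-2-yl)-3-methyl-3-(prop-2-en-1-yl)cyclopentan-1-one | S1CCCSC1[C@H]2C(=O)C[C@H](O[Si](C)(C)C(C)(C)C)[C@]2(C)CC=C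
F6 | step 6 | (1R,2R,3R,4S)-4-[(tert-butyldimethylsilyl)oxy]-2-(1,3-dithian-2-yl)-3-methyl-1-(propan-2-yl)-3-(prop-2-en-1-yl)cyclopentan-1-ol | S1CCCSC1[C@H]2[C@](O)(C(C)C)C[C@H](O[Si](C)(C)C(C)(C)C)[C@]2(C)CC=C
F7 | step 8 | (1R,2S,3R,4S)-4-[(tert-butyldimethylsilyl)oxy]-2-[(1R)-1-hydroxy-3-methylbut-3-en-1-yl]-3-methyl-1-(propan-2-yl)-3-(prop-2-en-1-yl)cyclopentan-1-ol | C=C(C)C[C@@H](O)[C@H]1[C@](O)(C(C)C)C[C@H](O[Si](C)(C)C(C)(C)C)[C@]1(C)CC=C
F8 | step 8 | (1R,2S,4R,5S,6R)-2-[(tert-butyldimethylsilyl)oxy]dauc-8-ene-4,6-diol | O[C@@H]1CC(C)=CC[C@@]2(C)[C@@H](O[Si](C)(C)C(C)(C)C)C[C@@](O)(C(C)C)[C@H]12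
F9 | step 8 | (1R,2S,4R,5R)-2-[(tert-butyldimethylsilyl)oxy]-4-hydroxydauc-8-en-6-one | O=C1CC(C)=CC[C@@]2(C)[C@@H](O[Si](C)(C)C(C)(C)C)C[C@@](O)(C(C)C)[C@H]12
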